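**Plan**

- Retrosynthesis: cut the O–acetyl bond, then C14–C15 and C13–CH3 (carboalumination of a C13≡C14 alkyne), then C8=C17 (Wittig on a C8 ketone), then in one event C5–C6 (ring B) together with the C3–C4 bond of ring A, and last C9–C10 (Ireland–Claisen).
- Enabling feature: in ring A the quaternary C4 carries a methyl and the oxidised one-carbon branch C19, and it sits next to the ring-fusion carbon C5, whose bond to C6 leads to a carbonyl position of ring B (C8). This is the product pattern of a conjugate Prins–semipinacol reaction of a 2-methylcyclohept-2-en-1-ol unit in which C19 is still a ring atom between C3 and C4.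
- Forward order: a cycloheptene (C10, C1, C2, C3, C19, C4, C5) is made first and C9 with its chain is attached to C10. The key step closes ring B (C5–C6) and contracts the seven-membered ring to ring A, C19 leaving the ring as the formyl group. Methylene and side chain follow.
- Stereochemistry: C10 by chirality transfer from a CBS-derived allylic alcohol in the Claisen step. C4 and C5 by anti addition across the ring alkene in the key step, the face being steered by a temporary C19 silyloxy centre (second CBS reduction). C9 by equilibration next to the C8 ketone. The 13E alkene by syn carbometalation.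

Key step: step 11

Remark: 3-methylcyclohept-2-en-1-one is taken as a catalogue compound; C9 is carried as a mixture of epimers from step 3 until it is set in step 13.

**Route**

Step 1
Reactants: 1 3-methylcyclohept-2-en-1-one
Product: 2 (R)-3-methylcyclohept-2-en-1-ol
Conditions: (S)-2-methyl-CBS-oxazaborolidine (0.1 equiv), BH3·SMe2, THF, −20 °C; MeOH quench
Reagents that add atoms: none
Why: CBS reduction, in which the oxazaborolidine–borane complex binds the enone carbonyl with the alkenyl arm as the large group and delivers hydride to one face, should set the carbinol centre as R by 1,2-reduction.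

Step 2
Reactants: 2 (R)-3-methylcyclohept-2-en-1-ol; 3 hex-5-ynoic acid
Product: 4 (R)-3-methylcyclohept-2-en-1-yl hex-5-ynoate
Conditions: DCC, DMAP (cat.), CH2Cl2, 0 °C to rt
Reagents that add atoms: none
Why: Steglich esterification is neutral, so the ionisable allylic C–O bond and the carbinol centre should be kept.

Step 3
Reactants: 4 (R)-3-methylcyclohept-2-en-1-yl hex-5-ynoate
Product: 7 2-[(S)-1-methylcyclohept-2-en-1-yl]-6-(trimethylsilyl)hex-5-ynoic acid (C2 epimers), via silyl ketene acetal 5 (not isolated), via trimethylsilyl ester 6 (not isolated)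
Conditions: LiN(i-Pr)2 (2.2 equiv), THF, −78 °C; Me3SiCl (3 equiv), −78 to 60 °C; dilute aq. HCl
Reagents that add atoms: chlorotrimethylsilane C[Si](C)(C)Cl
Why: Ireland–Claisen rearrangement is suprafacial across the ring allyl unit, so the new C9–C10 bond should form on the face the C–O bond leaves and transfer the R carbinol centre to the quaternary C10 (S), while the second equivalent of base turns the alkyne C–H into a C–SiMe3 cap that protects it up to step 12.

Step 4
Reactants: 7 2-[(S)-1-methylcyclohept-2-en-1-yl]-6-(trimethylsilyl)hex-5-ynoic acid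
Product: 9 N-methoxy-N-methyl-2-[(S)-1-methylcyclohept-2-en-1-yl]-6-(trimethylsilyl)hex-5-ynamide, via acid chloride 8 (not isolated)
Conditions: (COCl)2, DMF (cat.), CH2Cl2, 0 °C; then MeNH(OMe)·HCl, pyridine, 0 °C to rt
Reagents that add atoms: N,O-dimethylhydroxylamine hydrochloride CNOC.Cl
Why: Weinreb amide formation through the acid chloride should work on the hindered acid and gives an acyl group that is inert in steps 5 to 9 and accepts one equivalent of a Grignard reagent in step 10.

Step 5
Reactants: 9 N-methoxy-N-methyl-2-[(S)-1-methylcyclohept-2-en-1-yl]-6-(trimethylsilyl)hex-5-ynamide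
Product: 10 N-methoxy-N-methyl-2-[(S)-1-methyl-4-oxocyclohept-2-en-1-yl]-6-(trimethylsilyl)hex-5-ynamide
Conditions: t-BuOOH (5 equiv), Pd(OH)2 on carbon (cat.), K2CO3, CH2Cl2, 0 °C to rt
Reagents that add atoms: tert-butyl hydroperoxide CC(C)(C)OO
Why: Allylic C–H oxidation of a cycloalkene to the enone should occur at C19, the only allylic CH2 (the other allylic carbon is the quaternary C10), because trapping of the allyl radical at the hindered C5 end is disfavoured.

Step 6
Reactants: 10 N-methoxy-N-methyl-2-[(S)-1-methyl-4-oxocyclohept-2-en-1-yl]-6-(trimethylsilyl)hex-5-ynamide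
Product: 11 N-methoxy-N-methyl-2-[(R)-3-iodo-1-methyl-4-oxocyclohept-2-en-1-yl]-6-(trimethylsilyl)hex-5-ynamide (same spatial arrangement at the quaternary carbon; the descriptor changes by priority only)
Conditions: I2, pyridine, CH2Cl2, rt
Reagents that add atoms: iodine II
Why: α-Iodination of a cyclic enone by conjugate addition of pyridine, iodination of the enolate and elimination should put iodine on C4.

Step 7
Reactants: 11 N-methoxy-N-methyl-2-[(R)-3-iodo-1-methyl-4-oxocyclohept-2-en-1-yl]-6-(trimethylsilyl)hex-5-ynamide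
Product: 12 N-methoxy-N-methyl-2-[(S)-1,3-dimethyl-4-oxocyclohept-2-en-1-yl]-6-(trimethylsilyl)hex-5-ynamide
Conditions: Me4Sn, Pd2(dba)3 (cat.), AsPh3, CuI, NMP, 60 °C
Reagents that add atoms: tetramethylstannane C[Sn](C)(C)C
Why: Stille coupling of a 2-iodoenone with Me4Sn should install the future C18 methyl on C4 without touching the alkynylsilane or the amide.

Step 8
Reactants: 12 N-methoxy-N-methyl-2-[(S)-1,3-dimethyl-4-oxocyclohept-2-en-1-yl]-6-(trimethylsilyl)hex-5-ynamide
Product: 13 N-methoxy-N-methyl-2-[(1S,4S)-4-hydroxy-1,3-dimethylcyclohept-2-en-1-yl]-6-(trimethylsilyl)hex-5-ynamide (hydroxyl cis to the C1 methyl)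
Conditions: (R)-2-methyl-CBS-oxazaborolidine (0.2 equiv), catecholborane, toluene, −78 °C
Reagents that add atoms: none
Why: CBS reduction of a 2-substituted cyclic enone is reagent-controlled, so the (R)-catalyst should set C19 as S (hydroxyl cis to the C10 methyl), and catecholborane at −78 °C leaves the alkyne and the amide alone.

Step 9
Reactants: 13 N-methoxy-N-methyl-2-[(1S,4S)-4-hydroxy-1,3-dimethylcyclohept-2-en-1-yl]-6-(trimethylsilyl)hex-5-ynamide
Product: 14 N-methoxy-N-methyl-2-[(1S,4S)-4-(tert-butyldimethylsilyloxy)-1,3-dimethylcyclohept-2-en-1-yl]-6-(trimethylsilyl)hex-5-ynamide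
Conditions: t-BuMe2SiCl, imidazole, DMF, rt
Reagents that add atoms: tert-butyldimethylsilyl chloride CC(C)(C)[Si](C)(C)Cl
Why: Silylation of the secondary allylic alcohol should be routine and gives the bulky silyl ether that is both trigger and conformational control element of step 11.

Step 10
Reactants: 14 N-methoxy-N-methyl-2-[(1S,4S)-4-(tert-butyldimethylsilyloxy)-1,3-dimethylcyclohept-2-en-1-yl]-6-(trimethylsilyl)hex-5-ynamide
Product: 15 4-[(1S,4S)-4-(tert-butyldimethylsilyloxy)-1,3-dimethylcyclohept-2-en-1-yl]-8-(trimethylsilyl)oct-1-en-7-yn-3-one (C4 epimers)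
Conditions: CH2=CHMgBr (3 equiv), THF, −78 to 0 °C; cold aq. NH4Cl
Reagents that add atoms: vinylmagnesium bromide C=C[Mg]Br
Why: Grignard addition to a Weinreb amide stops at the chelated adduct and should give the vinyl ketone on cold quench, the C–SiMe3 cap preventing deprotonation of the alkyne.

Step 11
Reactants: 15 4-[(1S,4S)-4-(tert-butyldimethylsilyloxy)-1,3-dimethylcyclohept-2-en-1-yl]-8-(trimethylsilyl)oct-1-en-7-yn-3-one
Product: 16 8-oxo-14-(trimethylsilyl)-15,16,17-trinorlabd-13-yn-19-al (4α-methyl, 4β-formyl, 5α-H, 10β-methyl; C9 epimers)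
Conditions: Me2AlCl (2 equiv), CH2Cl2, −78 to −40 °C; MeOH then aq. NaHCO3 at −78 °C
Reagents that add atoms: none
Why: Proposed new method: Me2AlCl bound to the vinyl ketone makes C6 electrophilic, C5 of the ring alkene (C4=C5) attacks it, and the tertiary cation that builds up at C4 is quenched in the same event by the 1,2-shift of C3 from the silyloxy carbon C19 to C4 (semipinacol), which contracts the cycloheptene to ring A and leaves C19 as the formyl group once the silyl group is lost to chloride; the closest known reactions are the acetal-initiated Prins–pinacol ring contraction and the alkylaluminium halide-promoted addition of alkenes to enones. Ring B closes by a 6-endo-trig attack on the enone (exo with respect to the ring alkene) through a chair, and ring A is not closed but arises from the seven-membered ring by the ring-contracting 1,2-alkyl shift. C4 and C5 are set together by anti addition across the cis ring alkene, C6 to one face of C5 and C3 to the other face of C4, which puts the formyl group anti to H-5 and therefore axial on the face of the C10 methyl, as in the 19-oic acids. The face is chosen by the cycloheptene chair in which the branched chain on C10 is pseudo-equatorial and the OSiMe2t-Bu group is pseudo-axial to avoid allylic 1,2-strain with the C4 methyl: both preferences coincide only because the silyloxy group was set cis to the C10 methyl in step 8, and they deliver C6 syn to that methyl (trans ring fusion) while C3 migrates on the opposite face. The step needs alkyl shift to win over hydride shift and over ene-type proton loss, which the same conformation should secure because the C19–H bond lies near the nodal plane of the C4 cation whereas the C19–C3 bond is aligned with it and is pushed by the oxygen lone pair; the alkynylsilane is a weaker and badly placed nucleophile. C9 is not touched and is set in step 13.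

Step 12
Reactants: 16 8-oxo-14-(trimethylsilyl)-15,16,17-trinorlabd-13-yn-19-al
Product: 17 8-oxo-14-(trimethylsilyl)-15,16,17-trinorlabd-13-yn-19-oic acid (C9 epimers)
Conditions: NaClO2, NaH2PO4, 2-methylbut-2-ene, t-BuOH/H2O, rt
Reagents that add atoms: sodium chlorite [Na+].[O-]Cl=O
Why: Pinnick oxidation should convert the hindered, non-enolisable aldehyde to the acid while the scavenger removes HOCl and the ketone and alkyne stay untouched.

Step 13
Reactants: 17 8-oxo-14-(trimethylsilyl)-15,16,17-trinorlabd-13-yn-19-oic acid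
Product: 18 8-oxo-15,16,17-trinorlabd-13-yn-19-oic acid (9α-H, side chain 9β)
Conditions: NaOMe, MeOH, 40 °C; then aq. HCl to pH 3
Reagents that add atoms: none
Why: Methoxide should cleave the alkynyl C–Si bond and equilibrate C9 through the C8 enolate to the more stable epimer with the side chain equatorial (the labdane configuration), C4 being quaternary and unable to epimerise.

Step 14
Reactants: 18 8-oxo-15,16,17-trinorlabd-13-yn-19-oic acid
Product: 19 15,16-dinorlabd-8(17)-en-13-yn-19-oic acid
Conditions: Ph3PCH3Br, KOt-Bu, THF, 0 °C to reflux; then aq. HCl to pH 3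
Reagents that add atoms: methyltriphenylphosphonium bromide C[P+](c1ccccc1)(c1ccccc1)c1ccccc1.[Br-]
Why: Wittig methylenation of the hindered C8 ketone with excess ylide should give the exocyclic alkene, the acid being protected as its carboxylate and C9 already at its stable configuration.

Step 15
Reactants: 19 15,16-dinorlabd-8(17)-en-13-yn-19-oic acid
Product: 21 isocupressic acid [15-hydroxylabda-8(17),13E-dien-19-oic acid], via alkenylalane 20 (not isolated)
Conditions: Me3Al (4 equiv), Cp2ZrCl2 (0.25 equiv), CH2Cl2, 0 °C to rt; then (CH2O)n, THF, 0 °C to rt; aq. HCl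
Reagents that add atoms: trimethylaluminium C[Al](C)C; paraformaldehyde (as formaldehyde) C=O
Why: Negishi carboalumination adds Me–Al syn across the terminal alkyne with Al on the terminal carbon, and the E alkenylalane should add to formaldehyde with retention to give the E allylic alcohol, the acid being masked in situ as its aluminium carboxylate and the 1,1-disubstituted alkene being unreactive.

Step 16
Reactants: 21 isocupressic acid
Product: 22 15-acetoxyisocupressic acid [(1S,4aR,5S,8aR)-5-[(E)-5-acetoxy-3-methylpent-3-en-1-yl]-1,4a-dimethyl-6-methylidenedecahydronaphthalene-1-carboxylic acid]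
Conditions: Ac2O, pyridine, DMAP (cat.), CH2Cl2, 0 °C to rt; aqueous work-up
Reagents that add atoms: acetic anhydride CC(=O)OC(C)=O
Why: DMAP-catalysed acetylation should take the primary allylic alcohol, while the hindered axial acid is not acylated irreversibly because any mixed anhydride is hydrolysed in the aqueous work-up.

**Compound list**

1 | 3-methylcyclohept-2-en-1-one | CC1=CC(=O)CCCC1 | starting material
2 | (R)-3-methylcyclohept-2-en-1-ol | CC1=C[C@H](O)CCCC1 | intermediate
3 | hex-5-ynoic acid | C#CCCCC(=O)O | starting material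
4 | (R)-3-methylcyclohept-2-en-1-yl hex-5-ynoate | CC1=C[C@H](OC(=O)CCCC#C)CCCC1 | intermediate
5 | silyl ketene acetal: 1-[(R)-3-methylcyclohept-2-en-1-yloxy]-1-(trimethylsilyloxy)-6-(trimethylsilyl)hex-1-en-5-yne | CC1=C[C@H](OC(O[Si](C)(C)C)=CCCC#C[Si](C)(C)C)CCCC1 | intermediate (not isolated)
6 | trimethylsilyl 2-[(S)-1-methylcyclohept-2-en-1-yl]-6-(trimethylsilyl)hex-5-ynoate (C2 epimers) | C[Si](C)(C)OC(=O)C(CCC#C[Si](C)(C)C)[C@@]1(C)CCCCC=C1 | intermediate (not isolated)
7 | 2-[(S)-1-methylcyclohept-2-en-1-yl]-6-(trimethylsilyl)hex-5-ynoic acid (C2 epimers) | OC(=O)C(CCC#C[Si](C)(C)C)[C@@]1(C)CCCCC=C1 | intermediate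
8 | 2-[(S)-1-methylcyclohept-2-en-1-yl]-6-(trimethylsilyl)hex-5-ynoyl chloride | ClC(=O)C(CCC#C[Si](C)(C)C)[C@@]1(C)CCCCC=C1 | intermediate (not isolated)
9 | N-methoxy-N-methyl-2-[(S)-1-methylcyclohept-2-en-1-yl]-6-(trimethylsilyl)hex-5-ynamide | CON(C)C(=O)C(CCC#C[Si](C)(C)C)[C@@]1(C)CCCCC=C1 | intermediate
10 | N-methoxy-N-methyl-2-[(S)-1-methyl-4-oxocyclohept-2-en-1-yl]-6-(trimethylsilyl)hex-5-ynamide | CON(C)C(=O)C(CCC#C[Si](C)(C)C)[C@@]1(C)CCCC(=O)C=C1 | intermediate
11 | N-methoxy-N-methyl-2-[(R)-3-iodo-1-methyl-4-oxocyclohept-2-en-1-yl]-6-(trimethylsilyl)hex-5-ynamide | CON(C)C(=O)C(CCC#C[Si](C)(C)C)[C@@]1(C)CCCC(=O)C(I)=C1 | intermediate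
12 | N-methoxy-N-methyl-2-[(S)-1,3-dimethyl-4-oxocyclohept-2-en-1-yl]-6-(trimethylsilyl)hex-5-ynamide | CON(C)C(=O)C(CCC#C[Si](C)(C)C)[C@@]1(C)CCCC(=O)C(C)=C1 | intermediate
13 | N-methoxy-N-methyl-2-[(1S,4S)-4-hydroxy-1,3-dimethylcyclohept-2-en-1-yl]-6-(trimethylsilyl)hex-5-ynamide | CON(C)C(=O)C(CCC#C[Si](C)(C)C)[C@@]1(C)CCC[C@H](O)C(C)=C1 | intermediate
14 | N-methoxy-N-methyl-2-[(1S,4S)-4-(tert-butyldimethylsilyloxy)-1,3-dimethylcyclohept-2-en-1-yl]-6-(trimethylsilyl)hex-5-ynamide | CON(C)C(=O)C(CCC#C[Si](C)(C)C)[C@@]1(C)CCC[C@H](O[Si](C)(C)C(C)(C)C)C(C)=C1 | intermediate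
15 | 4-[(1S,4S)-4-(tert-butyldimethylsilyloxy)-1,3-dimethylcyclohept-2-en-1-yl]-8-(trimethylsilyl)oct-1-en-7-yn-3-one (C4 epimers) | C=CC(=O)C(CCC#C[Si](C)(C)C)[C@@]1(C)CCC[C@H](O[Si](C)(C)C(C)(C)C)C(C)=C1 | intermediate
16 | 8-oxo-14-(trimethylsilyl)-15,16,17-trinorlabd-13-yn-19-al (C9 epimers) | O=C1CC[C@@H]2[C@](C)(CCC[C@]2(C)C=O)C1CCC#C[Si](C)(C)C | intermediate
17 | 8-oxo-14-(trimethylsilyl)-15,16,17-trinorlabd-13-yn-19-oic acid (C9 epimers) | O=C1CC[C@@H]2[C@](C)(CCC[C@]2(C)C(=O)O)C1CCC#C[Si](C)(C)C | intermediate
18 | 8-oxo-15,16,17-trinorlabd-13-yn-19-oic acid (9α-H) | O=C1CC[C@@H]2[C@](C)(CCC[C@]2(C)C(=O)O)[C@H]1CCC#C | intermediate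
19 | 15,16-dinorlabd-8(17)-en-13-yn-19-oic acid | C=C1CC[C@@H]2[C@](C)(CCC[C@]2(C)C(=O)O)[C@H]1CCC#C | intermediate
20 | alkenylalane: dimethylaluminium (13E)-14-(dimethylalumanyl)-15-norlabda-8(17),13-dien-19-oate | C=C1CC[C@@H]2[C@](C)(CCC[C@]2(C)C(=O)O[Al](C)C)[C@H]1CC/C(C)=C/[Al](C)C | intermediate (not isolated)
21 | isocupressic acid, 15-hydroxylabda-8(17),13E-dien-19-oic acid | C=C1CC[C@@H]2[C@](C)(CCC[C@]2(C)C(=O)O)[C@H]1CC/C(C)=C/CO | intermediate
22 | 15-acetoxyisocupressic acid | C=C1CC[C@@H]2[C@](C)(CCC[C@]2(C)C(=O)O)[C@H]1CC/C(C)=C/COC(C)=O | target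

**Count and risk**

Total steps: 16. Longest linear sequence: 16 steps (1 to 22).

Steps most likely to fail:

Step 11 (proposed new method). The enone may be too weak an electrophile, so that ene-type proton loss, aldol capture of the new aldehyde by the aluminium enolate, or attack on the other ring face (cis ring fusion) competes. The fallback uses the known acetal-initiated Prins–pinacol ring contraction; it keeps the same conformational control of the face. It sets out from 14: MeMgBr should give the C8 methyl ketone F1. LiN(i-Pr)2 and Me3SiCl should give its kinetic trimethylsilyl enol ether F2. HC(OMe)3 with Me3SiOTf (cat.) should give the β-keto dimethyl acetal F3. SnCl4 in CH2Cl2 at −78 °C should ionise the acetal to an oxocarbenium ion at C6, which C5 attacks with the same semipinacol shift, to give the 6-methoxy keto aldehyde F4. DBU should eliminate methanol to the Δ6 enone aldehyde F5, and conjugate reduction with [(Ph3P)CuH]6 comes back to the route at 16.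

Step 15. The free acid may protonate the alkenylalane or slow the carbometalation, so that conversion is incomplete. The fallback finishes the side chain by carbonyl olefination and sets out from 19: (Ph3P)AuNTf2-catalysed Markovnikov hydration of the terminal alkyne in wet dioxane should give the 13-oxo acid F6. Horner–Wadsworth–Emmons reaction with triethyl phosphonoacetate and NaH (one extra equivalent for the acid) should give the 13E ethyl enoate F7 after removal of the Z isomer. i-Bu2AlH in CH2Cl2 at −78 °C should reduce the conjugated ester while the hindered aluminium carboxylate is left, which comes back to the route at 21.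

Step 5. The allyl radical may be trapped at C5 (allylic transposition), or over-oxidation may occur. The fallback sets out from 9: SeO2 (cat.) with t-BuOOH in CH2Cl2 hydroxylates C19 by the ene and 2,3-sigmatropic sequence (Riley oxidation), which cannot transpose, and should give the allylic alcohol F8. Dess–Martin periodinane oxidises it and comes back to the route at 10.

Further compounds
F1 | step 11 | C8 methyl ketone: 3-[(1S,4S)-4-(tert-butyldimethylsilyloxy)-1,3-dimethylcyclohept-2-en-1-yl]-7-(trimethylsilyl)hept-6-yn-2-one | CC(=O)C(CCC#C[Si](C)(C)C)[C@@]1(C)CCC[C@H](O[Si](C)(C)C(C)(C)C)C(C)=C1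
F2 | step 11 | kinetic trimethylsilyl enol ether of F1 | C=C(O[Si](C)(C)C)C(CCC#C[Si](C)(C)C)[C@@]1(C)CCC[C@H](O[Si](C)(C)C(C)(C)C)C(C)=C1
F3 | step 11 | β-keto dimethyl acetal: 4-[(1S,4S)-4-(tert-butyldimethylsilyloxy)-1,3-dimethylcyclohept-2-en-1-yl]-1,1-dimethoxy-8-(trimethylsilyl)oct-7-yn-3-one | COC(OC)CC(=O)C(CCC#C[Si](C)(C)C)[C@@]1(C)CCC[C@H](O[Si](C)(C)C(C)(C)C)C(C)=C1
F4 | step 11 | 6-methoxy keto aldehyde: 6-methoxy-8-oxo-14-(trimethylsilyl)-15,16,17-trinorlabd-13-yn-19-al | O=C1CC(OC)[C@@H]2[C@](C)(CCC[C@]2(C)C=O)C1CCC#C[Si](C)(C)C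
F5 | step 11 | Δ6 enone aldehyde: 8-oxo-14-(trimethylsilyl)-15,16,17-trinorlabd-6-en-13-yn-19-al | O=C1C=C[C@@H]2[C@](C)(CCC[C@]2(C)C=O)C1CCC#C[Si](C)(C)C
F6 | step 15 | 13-oxo acid: 13-oxo-14,15-dinorlabd-8(17)-en-19-oic acid | C=C1CC[C@@H]2[C@](C)(CCC[C@]2(C)C(=O)O)[C@H]1CCC(C)=O
F7 | step 15 | 13E ethyl enoate: 15-ethyl hydrogen labda-8(17),13E-diene-15,19-dioate | C=C1CC[C@@H]2[C@](C)(CCC[C@]2(C)C(=O)O)[C@H]1CC/C(C)=C/C(=O)OCC
F8 | step 5 | allylic alcohol: N-methoxy-N-methyl-2-[(1S)-4-hydroxy-1-methylcyclohept-2-en-1-yl]-6-(trimethylsilyl)hex-5-ynamide | CON(C)C(=O)C(CCC#C[Si](C)(C)C)[C@@]1(C)CCCC(O)C=C1
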